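**Assumptions.** Genipin, produced in bulk from gardenia geniposide, is taken as an inexpensive commercial chiral-pool compound. Iridoid numbering is used throughout: C1 acetal CH, C3=C4(CO2Me), C5/C9 ring fusion, C6=C7, C8 spiro carbon, C10 O–CH, C11 alkylidene carbon, C12 lactone C=O, C13 benzylidene CH. The route is a paper design and has not been run; the key step (step 3) is a vinylogous extension of a known reaction type.

## Retrosynthetic overview

1. The E-benzylidene (C11=C13) comes last, by aldol condensation of the tetracyclic spirolactone with a protected 4-hydroxybenzaldehyde.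
2. The THF acetal (C1–O–C10) and then the γ-lactone (C8–O–C12) come from oxa-Michael addition of the C1 lactol onto a γ-hydroxy enoate, followed by lactonisation.
3. The key step makes the quaternary C8–O bond by a [2,3]-sigmatropic sulfoxide→sulfenate (Mislow–Evans) rearrangement within a Knoevenagel/rearrangement cascade on a genipin-derived enal; this also moves the alkene to C6=C7 and forms C10–C11.
4. The cyclopenta[c]pyran core with the C5/C9 stereocentres is bought as genipin; C8 is set by the convex face of that bicycle, and C1 and C10 by ring-fusion constraints.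

## Route

**Step 1**
Reactants: 1, genipin
Product: 2, 10-oxogenipin (the C10 enal; free C1 lactol)
Conditions: activated MnO2 (15 equiv), EtOAc, rt
Reagents that add atoms: none
Why: MnO2 oxidation is selective for the primary allylic alcohol over the non-allylic lactol and the β-alkoxyacrylate; no stereocentre is touched.

**Step 2**
Reactants: 2, 10-oxogenipin; 3, tert-butyldimethylsilyl chloride
Product: 4, 1-O-TBS-10-oxogenipin
Conditions: TBSCl, imidazole, DMF, 0 °C → rt
Reagents that add atoms: TBSCl, CC(C)(C)[Si](C)(C)Cl
Why: Silylation of the only OH turns the lactol into a silyl acetal, which stops ring-opening and amine condensation in step 3; the anomeric configuration does not matter because C1 is reset in step 4.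

**Step 3 (key step)**
Reactants: 4, 1-O-TBS-10-oxogenipin; 5, methyl 2-(phenylsulfinyl)acetate (racemic)
Product: 6, the 8β-hydroxy-Δ6,7 (E)-enoate (C8 tertiary alcohol; C8 carries the α-oriented (E)-CH=CH–CO2Me chain)
Conditions: PhS(O)CH2CO2Me (1.5 equiv), piperidine (3 equiv), MeCN, rt → 40 °C
Reagents that add atoms: methyl 2-(phenylsulfinyl)acetate, COC(=O)CS(=O)c1ccccc1 (supplies C11, the C12 ester and, from S=O, the C8 oxygen)
Why: This is a vinylogous sulfoxide–piperidine aldol (SPAC) cascade: Knoevenagel condensation, base-mediated deconjugation to the allylic sulfoxide C6=C7–C8=C10–C11H(S(O)Ph)CO2Me, then [2,3]-sigmatropic Mislow–Evans rearrangement with piperidine cleaving the sulfenate. Oxygen is delivered to C8 from the convex β-face (cis to H-5/H-9, away from the pyran ring), and the new C10=C11 alkene is E.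

**Step 4**
Reactants: 6, the 8β-hydroxy enoate
Product: 7, the tetracyclic spirolactone (des-benzylidene prismatomerin, C11 = CH2)
Conditions: TBAF (1.1 equiv), THF, 0 °C → rt; then DBU (0.2 equiv), rt
Reagents that add atoms: none
Why: Desilylation frees the lactol, which anomerises by ring–chain tautomerism; only the 1α-alkoxide can add 5-exo to C10 (oxa-Michael). The addition is reversible and is drained by lactonisation of the C8–OH onto the ester, so C1 and C10 are fixed by the cis-ring-fusion requirement from C9 and C8.

**Step 5**
Reactants: 7, the tetracyclic spirolactone; 8, 4-(tert-butyldimethylsilyloxy)benzaldehyde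
Product: 9, O-TBS-prismatomerin
Conditions: LiHMDS added to 7 + 8, THF, −78 °C; Ac2O, −78 → 0 °C; DBU, rt (one pot)
Reagents that add atoms: 4-(tert-butyldimethylsilyloxy)benzaldehyde, O=Cc1ccc(O[Si](C)(C)C(C)(C)C)cc1
Why: Aldol condensation: the lactone enolate is trapped in situ by the non-enolisable aldehyde before the β-acetal oxygen can eliminate, and E1cB loss of acetate (a far better leaving group than the ring oxygen) gives the thermodynamic E-benzylidene with the aryl group anti to the lactone C=O. The C5 and C9 protons are not acidic enough to epimerise.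

**Step 6**
Reactants: 9, O-TBS-prismatomerin
Product: 10, prismatomerin
Conditions: HF·pyridine, THF/pyridine, 0 °C
Reagents that add atoms: none
Why: Buffered fluoride desilylation of the aryl silyl ether avoids a free phenoxide and leaves the bis-acetal, enol ether, lactone and E-alkene intact.

## Compound list

1 | Genipin, methyl (1R,4aS,7aS)-1-hydroxy-7-(hydroxymethyl)-1,4a,5,7a-tetrahydrocyclopenta[c]pyran-4-carboxylate | COC(=O)C1=CO[C@@H](O)[C@H]2[C@@H]1CC=C2CO | starting material

2 | 10-Oxogenipin, methyl (4aS,7aS)-7-formyl-1-hydroxy-1,4a,5,7a-tetrahydrocyclopenta[c]pyran-4-carboxylate (genipin-type anomer drawn; lactol may be an anomeric mixture) | COC(=O)C1=CO[C@@H](O)[C@H]2[C@@H]1CC=C2C=O | intermediate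

3 | tert-Butyldimethylsilyl chloride | CC(C)(C)[Si](C)(C)Cl | starting material

4 | 1-O-TBS-10-oxogenipin (anomer drawn as in genipin; C1 is re-equilibrated in step 4) | COC(=O)C1=CO[C@@H](O[Si](C)(C)C(C)(C)C)[C@H]2[C@@H]1CC=C2C=O | intermediate

5 | Methyl 2-(phenylsulfinyl)acetate (racemic) | COC(=O)CS(=O)c1ccccc1 | starting material

6 | Methyl (4aS,7aS)-1-(TBS-oxy)-7-hydroxy-7-[(E)-3-methoxy-3-oxoprop-1-enyl]-1,4a,7,7a-tetrahydrocyclopenta[c]pyran-4-carboxylate; the C8 (iridoid) OH is β, cis to H-5 and H-9 | COC(=O)C1=CO[C@@H](O[Si](C)(C)C(C)(C)C)[C@H]2[C@@H]1C=C[C@@]2(O)/C=C/C(=O)OC | intermediate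

7 | Des-benzylidene prismatomerin: tetracycle with the C1–O–C10 THF acetal and the spiro γ-lactone C8–O–C(=O)–CH2–C10, C6=C7, and the C3=C4–CO2Me enol ether ester | COC(=O)C1=CO[C@@H]2O[C@H]3CC(=O)O[C@]34C=C[C@H]1[C@H]24 | intermediate

8 | 4-(tert-Butyldimethylsilyloxy)benzaldehyde | O=Cc1ccc(O[Si](C)(C)C(C)(C)C)cc1 | starting material

9 | O-TBS-prismatomerin (E-4-silyloxybenzylidene at C11) | COC(=O)C1=CO[C@@H]2O[C@H]3/C(=C\c4ccc(O[Si](C)(C)C(C)(C)C)cc4)C(=O)O[C@]34C=C[C@H]1[C@H]24 | intermediate

10 | Prismatomerin | COC(=O)C1=CO[C@@H]2O[C@H]3/C(=C\c4ccc(O)cc4)C(=O)O[C@]34C=C[C@H]1[C@H]24 | target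

## Summary

Total steps: 6. Longest linear sequence: 6 (fully linear from genipin).

Steps most likely to fail, each with a fallback that changes the approach:

1. **Step 3 (vinylogous SPAC / [2,3] rearrangement).** The enal is α-branched and hindered, the deconjugation is vinylogous rather than the usual simple case, and the C8 facial selectivity is only predicted. Fallback: convert enal 4 to its TBS dienol ether (TBSOTf, Et3N), carry out a Rubottom oxidation (DMDO) from the convex face to give the 8β-hydroxy-Δ6,7 aldehyde, then a Wittig reaction with Ph3P=CHCO2Me to reach the same enoate 6.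

2. **Step 5 (aldol on the β-alkoxy lactone).** The enolate can undergo E1cB opening of the THF acetal and the iridoid core is base-sensitive. Fallback: avoid the free enolate by trapping it as the silyl ketene acetal (LiHMDS/TMSCl internal quench) and running a Lewis-acid Mukaiyama aldol with 8, followed by mesylation and elimination.

3. **Step 4 (anomerisation / oxa-Michael / lactonisation cascade).** It may stall at the hydroxy ester, or the freed lactol may ring-open and decompose under base. Fallback: close the lactone first by E→Z isomerisation of the enoate in 6 (hν with catalytic PhSSPh) to the plumieride-type spirobutenolide, then desilylate so that the C1–OH adds to the more electrophilic butenolide and only one ring has to form.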